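**Plan**

1. Retrosynthesis: after deprotection, the C2–aryl bond of ring C is cut (aryl 1,4-addition to a chromone), the pyranone is unwound to a salicylaldehyde, and ring A is cut through C8–C8a, C6–C7 and C4a–C8a into 3-methoxycyclobutenone and a siloxyalkyne that carries the whole heptanoid arm.
2. The arm is cut at chain-C6=C7 (dehydration), chain-C7–aryl (Grignard addition), chain-C5–alkynyl (conjugate alkynylation), chain-C5=C6 (cross-metathesis) and chain-C3–C4 (allylboration).
3. Forward order: chain (chain-C3, then chain-C5), siloxyalkyne, ring A by benzannulation, ring C as a chromone, ring B aryl added last, deprotection.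
4. Stereochemistry: chain-C3 from Brown allylboration (reagent control), chain-C5 from rhodium-catalysed conjugate alkynylation (ligand control), C2 from rhodium-catalysed aryl addition (ligand control); the alkene is (E) because elimination gives the conjugated styrene.
5. Enabling feature: ring A (C4a to C8a) is a 1,3,5-trioxygenated benzene in which C8, bonded to chain-C5, lies between the oxygens on C7 and C8a, with the methoxy group para on C5. A siloxyalkyne (C7, C8) and a 3-methoxy vinylketene (C8a, C4a, C5, C6) assemble exactly this pattern.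

Key step: step 14

Numbering and abbreviation: flavanone numbering for rings A and C; chain-C1 to chain-C7 for the heptanoid arm (aryl groups on chain-C1 and chain-C7, oxygen on chain-C3, chain-C5 bonded to C8). R* = (1E,3S,5S)-5-[(tert-butyldimethylsilyl)oxy]-1,7-bis[4-(methoxymethoxy)phenyl]hept-1-en-3-yl.

Assumption: the sense of induction in the two rhodium-catalysed additions (steps 9 and 18) is assigned by analogy with the usual facial model for (R)-configured biaryl bisphosphines on (E)-enals and (S)-configured ones on cyclic enones; should a trial deliver the other face, the ligand antipode would be used and nothing else changes.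

**Route**

Step 1
Reactants: 1 ethoxyacetylene
Product: 2 3-ethoxycyclobut-2-en-1-one
Conditions: ketene (gas, from pyrolysis of acetone), CH2Cl2, −10 °C to rt
Reagents that add atoms: ketene, C=C=O
Why: Thermal [2+2] cycloaddition of ketene with an ynol ether, in which the nucleophilic β-carbon of the alkyne attacks the ketene carbonyl carbon so that the ethoxy group ends on C3.

Step 2
Reactants: 2 3-ethoxycyclobut-2-en-1-one
Product: 3 cyclobutane-1,3-dione
Conditions: cold aq. H2SO4, 0 °C; extraction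
Reagents that add atoms: water, O
Why: Acid hydrolysis of a vinylogous ester (addition–elimination at C3) should give the strongly acidic 1,3-dione.

Step 3
Reactants: 3 cyclobutane-1,3-dione
Product: 4 3-methoxycyclobut-2-en-1-one
Conditions: Me3SiCHN2, MeOH/Et2O, 0 °C
Reagents that add atoms: (trimethylsilyl)diazomethane, C[Si](C)(C)C=[N+]=[N-]
Why: O-Methylation of a vinylogous acid by a diazoalkane; the dione is symmetric, so only one enol ether can form.

Step 4
Reactants: 5 methyl 3-(4-hydroxyphenyl)propanoate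
Product: 6 methyl 3-[4-(methoxymethoxy)phenyl]propanoate
Conditions: MeOCH2Cl, i-Pr2NEt, CH2Cl2, 0 °C to rt
Reagents that add atoms: chloromethyl methyl ether, COCCl
Why: Williamson-type O-alkylation of the phenol; the MOM ether should survive every basic, organometallic and fluoride step that follows.

Step 5
Reactants: 6 methyl 3-[4-(methoxymethoxy)phenyl]propanoate
Product: 7 3-[4-(methoxymethoxy)phenyl]propanal
Conditions: i-Bu2AlH (1.1 equiv), CH2Cl2, −78 °C; aq. potassium sodium tartrate
Reagents that add atoms: none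
Why: Partial ester reduction; the tetrahedral aluminium hemiacetal is stable at −78 °C and releases the aldehyde only on work-up.

Step 6
Reactants: 7 3-[4-(methoxymethoxy)phenyl]propanal
Product: 8 (3S)-1-[4-(methoxymethoxy)phenyl]hex-5-en-3-ol
Conditions: (+)-Ipc2B(allyl) (reagent derived from (−)-α-pinene, pentane solution), Et2O, −78 °C; then NaOH, H2O2, 0 °C to rt
Reagents that add atoms: (+)-B-allyldiisopinocampheylborane, C=CCB([C@H]1C[C@H]2C[C@H](C2(C)C)[C@@H]1C)[C@H]1C[C@H]2C[C@H](C2(C)C)[C@@H]1C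
Why: Brown allylboration through a closed chair transition state; this reagent antipode adds to the re face of unbranched aliphatic aldehydes and so should set chain-C3 as (S).

Step 7
Reactants: 8 (3S)-homoallylic alcohol
Product: 9 tert-butyl({(3S)-1-[4-(methoxymethoxy)phenyl]hex-5-en-3-yl}oxy)dimethylsilane
Conditions: t-BuMe2SiCl, imidazole, DMF, rt
Reagents that add atoms: tert-butyldimethylsilyl chloride, CC(C)(C)[Si](C)(C)Cl
Why: Standard silylation of a secondary alcohol; the stereocentre is not touched.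

Step 8
Reactants: 9 homoallylic silyl ether; 10 crotonaldehyde
Product: 11 (2E,5S)-5-[(tert-butyldimethylsilyl)oxy]-7-[4-(methoxymethoxy)phenyl]hept-2-enal
Conditions: second-generation Grubbs catalyst (5 mol %), 10 (5 equiv), CH2Cl2, 40 °C
Reagents that add atoms: none
Why: Olefin cross-metathesis of a terminal alkene with an electron-poor partner, which should be selective for the cross product and for the (E)-enal.

Step 9
Reactants: 11 (E)-enal; 12 (triisopropylsilyl)acetylene
Product: 13 (3S,5S)-5-[(tert-butyldimethylsilyl)oxy]-7-[4-(methoxymethoxy)phenyl]-3-[(triisopropylsilyl)ethynyl]heptanal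
Conditions: [Rh(OAc)(C2H4)2]2 (2.5 mol %), (R)-DTBM-SEGPHOS (6 mol %), MeOH, 40 °C
Reagents that add atoms: none
Why: Rhodium-catalysed asymmetric conjugate alkynylation of an enal, in which the bulky silyl group suppresses alkyne dimerisation and the ligand selects the enal face; the chain-C3 silyloxy centre is remote, so chain-C5 is set under catalyst control.

Step 10
Reactants: 13 β-alkynyl aldehyde; 14 1-bromo-4-(methoxymethoxy)benzene
Product: 16 (3R,5S)-5-[(tert-butyldimethylsilyl)oxy]-1,7-bis[4-(methoxymethoxy)phenyl]-3-[(triisopropylsilyl)ethynyl]heptan-1-ol (both C1 epimers; the descriptor at the alkynyl carbon changes only through CIP priorities), via arylmagnesium bromide 15 (not isolated)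
Conditions: 14, Mg, THF, rt; then 13, THF, −78 to 0 °C; aq. NH4Cl
Reagents that add atoms: none
Why: Grignard 1,2-addition to the aldehyde; the new carbinol centre is removed in the next step, so its configuration does not matter.

Step 11
Reactants: 16 benzylic alcohol
Product: 17 tert-butyl({(3S,5S,6E)-1,7-bis[4-(methoxymethoxy)phenyl]-5-[(triisopropylsilyl)ethynyl]hept-6-en-3-yl}oxy)dimethylsilane
Conditions: Burgess reagent, toluene, 50 °C
Reagents that add atoms: none
Why: Burgess dehydration (syn-elimination of the sulfamate ester); only chain-C6 carries β-hydrogens, and the conjugated (E)-styrene should be the favoured product.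

Step 12
Reactants: 17 silyl-capped enyne
Product: 19 tert-butyl({(3S,5S,6E)-5-ethynyl-1,7-bis[4-(methoxymethoxy)phenyl]hept-6-en-3-yl}oxy)dimethylsilane, via silver acetylide 18 (not isolated)
Conditions: AgF (1.5 equiv), MeOH/THF, rt, dark; then 1 M HCl (aq.)
Reagents that add atoms: none
Why: Silver-assisted protiodesilylation of a bulky alkynylsilane through the silver acetylide; methanolic fluoride should be too weak to cleave the secondary alkyl silyl ether or the MOM ethers, and the medium is not basic enough to isomerise the skipped enyne.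

Step 13
Reactants: 19 terminal alkyne
Product: 22 tert-butyl({(3S,5S,6E)-1,7-bis[4-(methoxymethoxy)phenyl]-5-{[(triisopropylsilyl)oxy]ethynyl}hept-6-en-3-yl}oxy)dimethylsilane, via lithium acetylide 20 (not isolated), via lithium ynolate 21 (not isolated)
Conditions: LiN(SiMe3)2, THF, −78 °C; LiOOt-Bu (from t-BuOOH and LiN(SiMe3)2), −78 to 0 °C; i-Pr3SiOTf, −78 °C
Reagents that add atoms: tert-butyl hydroperoxide (as its lithium salt), CC(C)(C)OO; triisopropylsilyl trifluoromethanesulfonate, CC(C)[Si](OS(=O)(=O)C(F)(F)F)(C(C)C)C(C)C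
Why: Oxidation of a lithium acetylide by lithium tert-butyl peroxide to the ynolate, then O-silylation by the hard silyl triflate; deprotonation at the sp carbon is fast and the resulting anion should protect the neighbouring chain-C5–H from the amide base.

Step 14
Reactants: 22 siloxyalkyne; 4 3-methoxycyclobut-2-en-1-one
Product: 27 5-methoxy-2-R*-3-[(triisopropylsilyl)oxy]phenol, via methoxy vinylketene 23 (not isolated), via vinylcyclobutenone 24 (not isolated), via dienylketene 25 (not isolated), via cyclohexadienone 26 (not isolated)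
Conditions: 4 (2 equiv, added in portions), degassed toluene, 80 °C then 110 °C
Reagents that add atoms: none
Why: Heating opens 4 by 4π-electrocyclic ring opening to vinylketene 23, whose carbonyl carbon is attacked by the nucleophilic, chain-bearing carbon of 22 in a regioselective [2+2] cycloaddition that gives 24 and forms the C8–C8a and C6–C7 bonds. A second 4π-opening gives dienylketene 25, and ring A closes by 6π-electrocyclisation (C4a–C8a bond) to 26, which tautomerises to phenol 27. This is the Danheiser benzannulation of a cyclobutenone with a siloxyalkyne, which is known to give resorcinol monosilyl ethers. No stereocentre is created: the transient sp3 centre of 24 is lost on ring opening, and chain-C3 and chain-C5 are spectators. The required regiochemistry (chain-C5 on C8 between a free hydroxyl and a silyl ether, methoxy para) follows from the polarisation of the silyl ynol ether, and the neutral thermal conditions should leave the propargylic chain-C5 centre, the (E)-alkene and all ethers untouched. Adding 4 in portions keeps the ketene concentration low and should hold back O-acylation of 27.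

Step 15
Reactants: 27 ring A phenol
Product: 28 2-hydroxy-6-methoxy-3-R*-4-[(triisopropylsilyl)oxy]benzaldehyde
Conditions: MgCl2, Et3N, (CH2O)n, THF, reflux
Reagents that add atoms: paraformaldehyde (formaldehyde), C=O
Why: Casnati–Skattebøl ortho-formylation: the magnesium phenoxide delivers formaldehyde to the ortho carbon and a second formaldehyde accepts hydride; C4a is the only free ortho position, and the conditions are too mildly basic to touch the chain-C5–H.

Step 16
Reactants: 28 salicylaldehyde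
Product: 29 1-{2-hydroxy-6-methoxy-3-R*-4-[(triisopropylsilyl)oxy]phenyl}prop-2-yn-1-ol (both carbinol epimers)
Conditions: HC≡CMgBr (3.5 equiv), THF, 0 °C to rt; aq. NH4Cl
Reagents that add atoms: ethynylmagnesium bromide, C#C[Mg]Br
Why: Grignard 1,2-addition to the aldehyde after the first equivalent is consumed as the magnesium phenoxide; the acetylide is too weak a base to deprotonate chain-C5.

Step 17
Reactants: 29 hydroxybenzylic propargylic alcohol (used crude)
Product: 32 5-methoxy-8-R*-7-[(triisopropylsilyl)oxy]-4H-chromen-4-one, via ynone 30 (not isolated), via enaminone 31 (not isolated)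
Conditions: MnO2, CH2Cl2, rt; filtration; Et2NH, EtOH, rt to 40 °C
Reagents that add atoms: none
Why: MnO2 oxidation of the benzylic propargylic alcohol gives the ynone, aza-Michael addition of the amine gives the enaminone, and the phenol closes ring C by 6-endo addition–elimination with loss of the amine, which avoids the 5-exo mode.

Step 18
Reactants: 32 chromone; 33 {4-[(tert-butyldimethylsilyl)oxy]phenyl}boronic acid
Product: 34 (2S)-2-{4-[(tert-butyldimethylsilyl)oxy]phenyl}-5-methoxy-8-R*-7-[(triisopropylsilyl)oxy]-2,3-dihydro-4H-chromen-4-one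
Conditions: [Rh(OH)(cod)]2 (3 mol %), (S)-MeO-F12-BIPHEP (6.6 mol %), 33 (3 equiv), toluene/H2O, 40 °C
Reagents that add atoms: none
Why: Hayashi–Miyaura reaction (rhodium-catalysed asymmetric 1,4-addition of an arylboronic acid) on a chromone; the electron-poor bisphosphine speeds insertion into the deactivated enone and selects the face that gives C2 as (S), and base-free conditions should prevent ring opening of the flavanone.

Step 19
Reactants: 34 protected flavanone
Product: 36 (2S)-2-{4-[(tert-butyldimethylsilyl)oxy]phenyl}-8-[(1E,3S,5S)-5-[(tert-butyldimethylsilyl)oxy]-1,7-bis(4-hydroxyphenyl)hept-1-en-3-yl]-5-methoxy-7-[(triisopropylsilyl)oxy]-2,3-dihydro-4H-chromen-4-one, via bis(trimethylsilyl) ether 35 (not isolated)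
Conditions: Me3SiOTf, 2,2′-bipyridyl, MeCN, 0 °C to rt; then H2O
Reagents that add atoms: none
Why: Silyl-triflate-mediated acetal cleavage buffered by 2,2′-bipyridyl converts the two aryl MOM ethers into aryl trimethylsilyl ethers that hydrolyse on adding water; no Brønsted acid is present, which should spare the styrene, the chain-C5–aryl bond and the flavanone.

Step 20
Reactants: 36 bis-phenol
Product: 37 (2S)-7-hydroxy-2-(4-hydroxyphenyl)-8-[(1E,3S,5S)-5-hydroxy-1,7-bis(4-hydroxyphenyl)hept-1-en-3-yl]-5-methoxy-2,3-dihydro-4H-chromen-4-one (target)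
Conditions: HF·pyridine, pyridine, THF, 0 °C to rt
Reagents that add atoms: none
Why: Fluoride-mediated global desilylation of the two aryl silyl ethers and the secondary alkyl silyl ether; the buffered, weakly acidic medium should neither open the flavanone nor protonate the hydroxystyrene.

**Compound list**

1 | ethoxyacetylene (ethoxyethyne) | CCOC#C | starting material
2 | 3-ethoxycyclobut-2-en-1-one | CCOC1=CC(=O)C1 | intermediate
3 | cyclobutane-1,3-dione | O=C1CC(=O)C1 | intermediate
4 | 3-methoxycyclobut-2-en-1-one | COC1=CC(=O)C1 | intermediate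
5 | methyl 3-(4-hydroxyphenyl)propanoate | COC(=O)CCc1ccc(O)cc1 | starting material
6 | methyl 3-[4-(methoxymethoxy)phenyl]propanoate | COCOc1ccc(CCC(=O)OC)cc1 | intermediate
7 | 3-[4-(methoxymethoxy)phenyl]propanal | COCOc1ccc(CCC=O)cc1 | intermediate
8 | (3S)-1-[4-(methoxymethoxy)phenyl]hex-5-en-3-ol | C=CC[C@@H](O)CCc1ccc(OCOC)cc1 | intermediate
9 | tert-butyl({(3S)-1-[4-(methoxymethoxy)phenyl]hex-5-en-3-yl}oxy)dimethylsilane | C=CC[C@@H](O[Si](C)(C)C(C)(C)C)CCc1ccc(OCOC)cc1 | intermediate
10 | (E)-but-2-enal (crotonaldehyde) | C/C=C/C=O | starting material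
11 | (2E,5S)-5-[(tert-butyldimethylsilyl)oxy]-7-[4-(methoxymethoxy)phenyl]hept-2-enal | O=C/C=C/C[C@@H](O[Si](C)(C)C(C)(C)C)CCc1ccc(OCOC)cc1 | intermediate
12 | ethynyltri(propan-2-yl)silane, (triisopropylsilyl)acetylene | C#C[Si](C(C)C)(C(C)C)C(C)C | starting material
13 | (3S,5S)-5-[(tert-butyldimethylsilyl)oxy]-7-[4-(methoxymethoxy)phenyl]-3-[(triisopropylsilyl)ethynyl]heptanal | O=CC[C@@H](C#C[Si](C(C)C)(C(C)C)C(C)C)C[C@@H](O[Si](C)(C)C(C)(C)C)CCc1ccc(OCOC)cc1 | intermediate
14 | 1-bromo-4-(methoxymethoxy)benzene | COCOc1ccc(Br)cc1 | starting material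
15 | [4-(methoxymethoxy)phenyl]magnesium bromide | COCOc1ccc([Mg]Br)cc1 | intermediate
16 | (3R,5S)-5-[(tert-butyldimethylsilyl)oxy]-1,7-bis[4-(methoxymethoxy)phenyl]-3-[(triisopropylsilyl)ethynyl]heptan-1-ol, both C1 epimers | COCOc1ccc(C(O)C[C@@H](C#C[Si](C(C)C)(C(C)C)C(C)C)C[C@@H](O[Si](C)(C)C(C)(C)C)CCc2ccc(OCOC)cc2)cc1 | intermediate
17 | tert-butyl({(3S,5S,6E)-1,7-bis[4-(methoxymethoxy)phenyl]-5-[(triisopropylsilyl)ethynyl]hept-6-en-3-yl}oxy)dimethylsilane | COCOc1ccc(/C=C/[C@@H](C#C[Si](C(C)C)(C(C)C)C(C)C)C[C@@H](O[Si](C)(C)C(C)(C)C)CCc2ccc(OCOC)cc2)cc1 | intermediate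
18 | silver acetylide of 19 (R*–C≡C–Ag) | COCOc1ccc(/C=C/[C@@H](C#C[Ag])C[C@@H](O[Si](C)(C)C(C)(C)C)CCc2ccc(OCOC)cc2)cc1 | intermediate
19 | tert-butyl({(3S,5S,6E)-5-ethynyl-1,7-bis[4-(methoxymethoxy)phenyl]hept-6-en-3-yl}oxy)dimethylsilane | COCOc1ccc(/C=C/[C@@H](C#C)C[C@@H](O[Si](C)(C)C(C)(C)C)CCc2ccc(OCOC)cc2)cc1 | intermediate
20 | lithium acetylide of 19 (R*–C≡C–Li) | [Li]C#C[C@H](/C=C/c1ccc(OCOC)cc1)C[C@@H](O[Si](C)(C)C(C)(C)C)CCc1ccc(OCOC)cc1 | intermediate
21 | lithium 2-R*-ethyn-1-olate (lithium ynolate) | [Li+].[O-]C#C[C@H](/C=C/c1ccc(OCOC)cc1)C[C@@H](O[Si](C)(C)C(C)(C)C)CCc1ccc(OCOC)cc1 | intermediate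
22 | tert-butyl({(3S,5S,6E)-1,7-bis[4-(methoxymethoxy)phenyl]-5-{[(triisopropylsilyl)oxy]ethynyl}hept-6-en-3-yl}oxy)dimethylsilane (siloxyalkyne) | CC(C)[Si](OC#C[C@H](/C=C/c1ccc(OCOC)cc1)C[C@@H](O[Si](C)(C)C(C)(C)C)CCc1ccc(OCOC)cc1)(C(C)C)C(C)C | intermediate
23 | 3-methoxybuta-1,3-dien-1-one (methoxy vinylketene) | COC(=C)C=C=O | intermediate
24 | 4-(1-methoxyethenyl)-2-R*-3-[(triisopropylsilyl)oxy]cyclobut-2-en-1-one, both C4 epimers | COC(=C)C1C(=O)C([C@H](/C=C/c2ccc(OCOC)cc2)C[C@@H](O[Si](C)(C)C(C)(C)C)CCc2ccc(OCOC)cc2)=C1O[Si](C(C)C)(C(C)C)C(C)C | intermediate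
25 | (3E)-5-methoxy-2-R*-3-[(triisopropylsilyl)oxy]hexa-1,3,5-trien-1-one (dienylketene) | O=C=C([C@H](/C=C/c1ccc(OCOC)cc1)C[C@@H](O[Si](C)(C)C(C)(C)C)CCc1ccc(OCOC)cc1)/C(O[Si](C(C)C)(C(C)C)C(C)C)=C\C(OC)=C | intermediate
26 | 5-methoxy-2-R*-3-[(triisopropylsilyl)oxy]cyclohexa-2,4-dien-1-one | COC1=CC(O[Si](C(C)C)(C(C)C)C(C)C)=C([C@H](/C=C/c2ccc(OCOC)cc2)C[C@@H](O[Si](C)(C)C(C)(C)C)CCc2ccc(OCOC)cc2)C(=O)C1 | intermediate
27 | 5-methoxy-2-R*-3-[(triisopropylsilyl)oxy]phenol | COc1cc(O)c([C@H](/C=C/c2ccc(OCOC)cc2)C[C@@H](O[Si](C)(C)C(C)(C)C)CCc2ccc(OCOC)cc2)c(O[Si](C(C)C)(C(C)C)C(C)C)c1 | intermediate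
28 | 2-hydroxy-6-methoxy-3-R*-4-[(triisopropylsilyl)oxy]benzaldehyde | COc1cc(O[Si](C(C)C)(C(C)C)C(C)C)c([C@H](/C=C/c2ccc(OCOC)cc2)C[C@@H](O[Si](C)(C)C(C)(C)C)CCc2ccc(OCOC)cc2)c(O)c1C=O | intermediate
29 | 1-{2-hydroxy-6-methoxy-3-R*-4-[(triisopropylsilyl)oxy]phenyl}prop-2-yn-1-ol, both carbinol epimers | COc1cc(O[Si](C(C)C)(C(C)C)C(C)C)c([C@H](/C=C/c2ccc(OCOC)cc2)C[C@@H](O[Si](C)(C)C(C)(C)C)CCc2ccc(OCOC)cc2)c(O)c1C(O)C#C | intermediate
30 | 1-{2-hydroxy-6-methoxy-3-R*-4-[(triisopropylsilyl)oxy]phenyl}prop-2-yn-1-one | COc1cc(O[Si](C(C)C)(C(C)C)C(C)C)c([C@H](/C=C/c2ccc(OCOC)cc2)C[C@@H](O[Si](C)(C)C(C)(C)C)CCc2ccc(OCOC)cc2)c(O)c1C(=O)C#C | intermediate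
31 | (2E)-3-(diethylamino)-1-{2-hydroxy-6-methoxy-3-R*-4-[(triisopropylsilyl)oxy]phenyl}prop-2-en-1-one | COc1cc(O[Si](C(C)C)(C(C)C)C(C)C)c([C@H](/C=C/c2ccc(OCOC)cc2)C[C@@H](O[Si](C)(C)C(C)(C)C)CCc2ccc(OCOC)cc2)c(O)c1C(=O)/C=C/N(CC)CC | intermediate
32 | 5-methoxy-8-R*-7-[(triisopropylsilyl)oxy]-4H-chromen-4-one | COc1cc(O[Si](C(C)C)(C(C)C)C(C)C)c([C@H](/C=C/c2ccc(OCOC)cc2)C[C@@H](O[Si](C)(C)C(C)(C)C)CCc2ccc(OCOC)cc2)c2occc(=O)c12 | intermediate
33 | {4-[(tert-butyldimethylsilyl)oxy]phenyl}boronic acid | CC(C)(C)[Si](C)(C)Oc1ccc(B(O)O)cc1 | starting material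
34 | (2S)-2-{4-[(tert-butyldimethylsilyl)oxy]phenyl}-5-methoxy-8-R*-7-[(triisopropylsilyl)oxy]-2,3-dihydro-4H-chromen-4-one | COc1cc(O[Si](C(C)C)(C(C)C)C(C)C)c([C@H](/C=C/c2ccc(OCOC)cc2)C[C@@H](O[Si](C)(C)C(C)(C)C)CCc2ccc(OCOC)cc2)c2c1C(=O)C[C@@H](c1ccc(O[Si](C)(C)C(C)(C)C)cc1)O2 | intermediate
35 | (2S)-2-{4-[(tert-butyldimethylsilyl)oxy]phenyl}-8-[(1E,3S,5S)-5-[(tert-butyldimethylsilyl)oxy]-1,7-bis{4-[(trimethylsilyl)oxy]phenyl}hept-1-en-3-yl]-5-methoxy-7-[(triisopropylsilyl)oxy]-2,3-dihydro-4H-chromen-4-one | COc1cc(O[Si](C(C)C)(C(C)C)C(C)C)c([C@H](/C=C/c2ccc(O[Si](C)(C)C)cc2)C[C@@H](O[Si](C)(C)C(C)(C)C)CCc2ccc(O[Si](C)(C)C)cc2)c2c1C(=O)C[C@@H](c1ccc(O[Si](C)(C)C(C)(C)C)cc1)O2 | intermediate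
36 | (2S)-2-{4-[(tert-butyldimethylsilyl)oxy]phenyl}-8-[(1E,3S,5S)-5-[(tert-butyldimethylsilyl)oxy]-1,7-bis(4-hydroxyphenyl)hept-1-en-3-yl]-5-methoxy-7-[(triisopropylsilyl)oxy]-2,3-dihydro-4H-chromen-4-one | COc1cc(O[Si](C(C)C)(C(C)C)C(C)C)c([C@H](/C=C/c2ccc(O)cc2)C[C@@H](O[Si](C)(C)C(C)(C)C)CCc2ccc(O)cc2)c2c1C(=O)C[C@@H](c1ccc(O[Si](C)(C)C(C)(C)C)cc1)O2 | intermediate
37 | (2S)-7-hydroxy-2-(4-hydroxyphenyl)-8-[(1E,3S,5S)-5-hydroxy-1,7-bis(4-hydroxyphenyl)hept-1-en-3-yl]-5-methoxy-2,3-dihydro-4H-chromen-4-one | COc1cc(O)c([C@H](/C=C/c2ccc(O)cc2)C[C@@H](O)CCc2ccc(O)cc2)c2c1C(=O)C[C@@H](c1ccc(O)cc1)O2 | target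

**Step count**

Total: 20 steps. Longest linear sequence: 17 steps (steps 4 to 20, from 5 to 37). Steps 1 to 3 make cyclobutenone 4, which joins at step 14.

**Steps most likely to fail**

Step 14 (benzannulation). The vinylogous-ester cyclobutenone may open too slowly, so that the siloxyalkyne degrades thermally first, or the vinylketene may be captured by the product phenol. The fallback makes the same vinylketene at ambient temperature by a Wolff rearrangement instead of by ring opening. Commercial 3,3-dimethoxybutan-2-one would lose methanol under acid catalysis to give 3-methoxybut-3-en-2-one F1. Trifluoroacetylation of its lithium enolate with 2,2,2-trifluoroethyl trifluoroacetate would give 1,1,1-trifluoro-5-methoxyhex-5-ene-2,4-dione F2, and detrifluoroacetylative diazo transfer with methanesulfonyl azide, Et3N and water would give 1-diazo-3-methoxybut-3-en-2-one F3. Irradiating F3 at 365 nm in CH2Cl2 in the presence of 22 should give 23 and from it vinylcyclobutenone 24; at this wavelength the alkoxystyrene does not absorb. Heating 24 in toluene then completes the sequence. The fallback sets out from 22 and returns to the route at 27.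

Step 18 (aryl addition to the chromone). Turnover may be poor at the electron-rich chromone with its large C8 substituent, protodeboronation may outrun insertion, or facial control may be incomplete. The fallback gives up catalyst control. {4-[(tert-Butyldimethylsilyl)oxy]phenyl}magnesium bromide F4, made from commercial (4-bromophenoxy)(tert-butyl)dimethylsilane and Mg, would be added to 32 with catalytic CuBr·SMe2 in THF at −78 to −40 °C. This conjugate addition should give 34 together with its C2 epimer, (2R)-2-{4-[(tert-butyldimethylsilyl)oxy]phenyl}-5-methoxy-8-R*-7-[(triisopropylsilyl)oxy]-2,3-dihydro-4H-chromen-4-one F5. The two are diastereomers because of the chain stereocentres and would be separated by chromatography. The fallback sets out from 32 and returns at 34.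

Step 17 (oxidation and ring C closure; the lability of 29 from step 16 belongs here). The free, electron-rich hydroxybenzylic alcohol may lose water to an ortho-quinone methide, the phenol may be oxidised by MnO2, or the ynone may close in the 5-exo mode. The fallback masks the phenol before the carbinol is made. Silylation of 28 with t-BuMe2SiOTf and 2,6-lutidine would give 2-[(tert-butyldimethylsilyl)oxy]-6-methoxy-3-R*-4-[(triisopropylsilyl)oxy]benzaldehyde F6. Ethynylmagnesium bromide would then give 1-{2-[(tert-butyldimethylsilyl)oxy]-6-methoxy-3-R*-4-[(triisopropylsilyl)oxy]phenyl}prop-2-yn-1-ol F7, and MnO2 or Dess–Martin periodinane would give 1-{2-[(tert-butyldimethylsilyl)oxy]-6-methoxy-3-R*-4-[(triisopropylsilyl)oxy]phenyl}prop-2-yn-1-one F8. Diethylamine in ethanol should add to the ynone, cleave the ortho silyl ether and close the pyranone in the 6-endo mode. The fallback sets out from 28 and returns at 32.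

**Further compounds**

F1 | step 14 | 3-methoxybut-3-en-2-one | COC(=C)C(C)=O
F2 | step 14 | 1,1,1-trifluoro-5-methoxyhex-5-ene-2,4-dione | COC(=C)C(=O)CC(=O)C(F)(F)F
F3 | step 14 | 1-diazo-3-methoxybut-3-en-2-one | COC(=C)C(=O)C=[N+]=[N-]
F4 | step 18 | {4-[(tert-butyldimethylsilyl)oxy]phenyl}magnesium bromide | CC(C)(C)[Si](C)(C)Oc1ccc([Mg]Br)cc1
F5 | step 18 | (2R)-2-{4-[(tert-butyldimethylsilyl)oxy]phenyl}-5-methoxy-8-R*-7-[(triisopropylsilyl)oxy]-2,3-dihydro-4H-chromen-4-one | COc1cc(O[Si](C(C)C)(C(C)C)C(C)C)c([C@H](/C=C/c2ccc(OCOC)cc2)C[C@@H](O[Si](C)(C)C(C)(C)C)CCc2ccc(OCOC)cc2)c2c1C(=O)C[C@H](c1ccc(O[Si](C)(C)C(C)(C)C)cc1)O2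
F6 | step 17 | 2-[(tert-butyldimethylsilyl)oxy]-6-methoxy-3-R*-4-[(triisopropylsilyl)oxy]benzaldehyde | COc1cc(O[Si](C(C)C)(C(C)C)C(C)C)c([C@H](/C=C/c2ccc(OCOC)cc2)C[C@@H](O[Si](C)(C)C(C)(C)C)CCc2ccc(OCOC)cc2)c(O[Si](C)(C)C(C)(C)C)c1C=O
F7 | step 17 | 1-{2-[(tert-butyldimethylsilyl)oxy]-6-methoxy-3-R*-4-[(triisopropylsilyl)oxy]phenyl}prop-2-yn-1-ol | COc1cc(O[Si](C(C)C)(C(C)C)C(C)C)c([C@H](/C=C/c2ccc(OCOC)cc2)C[C@@H](O[Si](C)(C)C(C)(C)C)CCc2ccc(OCOC)cc2)c(O[Si](C)(C)C(C)(C)C)c1C(O)C#C
F8 | step 17 | 1-{2-[(tert-butyldimethylsilyl)oxy]-6-methoxy-3-R*-4-[(triisopropylsilyl)oxy]phenyl}prop-2-yn-1-one | COc1cc(O[Si](C(C)C)(C(C)C)C(C)C)c([C@H](/C=C/c2ccc(OCOC)cc2)C[C@@H](O[Si](C)(C)C(C)(C)C)CCc2ccc(OCOC)cc2)c(O[Si](C)(C)C(C)(C)C)c1C(=O)C#C
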